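**Retrosynthetic overview**
- Target ⇒ ring B exo-methylene ketone: the C3 chlorohydrin comes from HCl opening of a spiro-epoxide made by nucleophilic epoxidation; the CH2Cl carbon comes from formaldehyde.
- Ring A cis-bromohydrin ⇒ α-bromoketone ⇒ trans-bromohydrin of a C9=C10 alkene; the C7 methylidene comes from carbonyl methylenation.
- Spiro[5.5] core ⇒ key step: acetal-triggered vinylogous semipinacol ring expansion of a cyclopentenol (ring A, 5→6) onto C6 of ring B, which creates the quaternary spirocentre.
- Carbinol ⇒ acetal of 3-bromocyclohex-2-enone (ring B, present from the start) + 2,2-dimethylcyclopent-3-enone (from 2-methylcyclopent-2-enone and MeI); ring A is formed last, by the expansion.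

Assumption: all names use one fixed spiro[5.5]undecane numbering (ring B = C1–C5, spiro atom C6, ring A = C7–C11); the C6 descriptor changes from S to R at step 6 only because CIP priorities change (C7=O versus C7=CH2); the enantiomer of the chiral acid in step 4 is chosen to give 6S-9.

Step 1
Reactants: 1 3-bromocyclohex-2-en-1-one
Product: 2 7-bromo-1,4-dioxaspiro[4.5]dec-6-ene
Conditions: Me3SiOCH2CH2OSiMe3 (1.3 equiv), Me3SiOTf (2 mol %), CH2Cl2, −78 to −20 °C
Reagents that add atoms: 1,2-bis(trimethylsilyloxy)ethane C[Si](C)(C)OCCO[Si](C)(C)C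
Why: Aprotic low-temperature acetalisation with the bis-silyl ether (Noyori-type dioxolane formation) masks the enone carbonyl without moving the C=C bond, so the bromine-bearing carbon can later be lithiated and the allylic acetal can serve as the cation trigger in step 4.

Step 2
Reactants: 3 2-methylcyclopent-2-en-1-one
Product: 4 2,2-dimethylcyclopent-3-en-1-one
Conditions: KOt-Bu (1.1 equiv), THF, 0 °C; MeI (1.2 equiv), 0 °C to rt
Reagents that add atoms: iodomethane CI
Why: γ-Deprotonation under equilibrating conditions gives the extended dienolate, which is methylated at its α-carbon C2 (deconjugative α-alkylation of an enone), creating the gem-dimethyl carbon beside the ketone and moving the alkene to C3=C4.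

Step 3
Reactants: 2 7-bromo-1,4-dioxaspiro[4.5]dec-6-ene; 4 2,2-dimethylcyclopent-3-en-1-one
Product: 7 rac-1-(1,4-dioxaspiro[4.5]dec-6-en-7-yl)-2,2-dimethylcyclopent-3-en-1-ol, via vinyllithium 5 (not isolated), via vinylcerium dichloride 6 (not isolated)
Conditions: 2, t-BuLi (2.0 equiv), THF, −78 °C; CeCl3 (1.1 equiv), −78 °C; 4, −78 °C; H2O
Reagents that add atoms: none
Why: Bromine–lithium exchange followed by transmetalation to the weakly basic organocerium (CeCl3-mediated 1,2-addition) lets the alkenyl nucleophile add to the carbonyl of the easily enolised ketone 4; the carbinol is racemic, which is harmless because this stereocentre disappears in step 4.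

Step 4
Reactants: 7 rac-1-(1,4-dioxaspiro[4.5]dec-6-en-7-yl)-2,2-dimethylcyclopent-3-en-1-ol
Product: 9 (6S)-2,2-(ethylenedioxy)-11,11-dimethylspiro[5.5]undec-9-en-7-one, via hydroxyethyl enol ether 8 (not isolated)
Conditions: 3,3'-bis(2,4,6-triisopropylphenyl)-1,1'-binaphthyl-2,2'-diyl N-(trifluoromethylsulfonyl)phosphoramide (5 mol %; the antipode that gives 6S), toluene, 5 Å MS, −40 °C
Reagents that add atoms: none
Why: Proposed new method: the chiral acid opens the allylic dioxolane to a 2-(2-hydroxyethoxy)allyl cation with positive charge at C6, the quaternary allylic carbon C11 (a far better migrating group than the CH2) shifts from the carbinol carbon to one face of C6 inside the chiral ion pair while the carbinol becomes the C7 ketone (5→6 ring expansion, driven by C=O formation), and the tethered hydroxyl re-closes enol ether 8 to the dioxolane so the acid turns over; because the only stereocentre of 7 is destroyed and rotation about C6–C7 lets either enantiomer present C11 to the favoured face, the reaction is enantioconvergent and sets the spirocentre; the closest known reaction types are the amine-catalysed vinylogous α-ketol (semipinacol-type) rearrangement of 3-(1-hydroxycyclobutyl)enones and chiral-acid-catalysed semipinacol and Wagner–Meerwein shifts, none of which uses an acetal trigger, a cyclopentanol donor or a racemic carbinol.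

Step 5
Reactants: 9 (6S)-2,2-(ethylenedioxy)-11,11-dimethylspiro[5.5]undec-9-en-7-one
Product: 10 (6S,9R,10R)-10-bromo-2,2-(ethylenedioxy)-9-hydroxy-11,11-dimethylspiro[5.5]undecan-7-one
Conditions: NBS (1.05 equiv), acetone–H2O 4:1, 0 °C, dark
Reagents that add atoms: N-bromosuccinimide O=C1CCC(=O)N1Br; water O
Why: Bromohydrin formation: in the conformer of 9 enforced by the acetal (C7 carbonyl oxygen turned away from the axial acetal oxygen, C1 pseudo-axial on ring A) only the bromonium on the C1 face can be opened trans-diaxially (Fürst–Plattner) by water at C9 from the open convex face, and the neopentyl C10 is not attacked, so bromine ends at C10 cis to C1 (10R) with the hydroxyl trans at C9.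

Step 6
Reactants: 10 (6S,9R,10R)-10-bromo-2,2-(ethylenedioxy)-9-hydroxy-11,11-dimethylspiro[5.5]undecan-7-one
Product: 11 (6R,9R,10R)-10-bromo-2,2-(ethylenedioxy)-11,11-dimethyl-7-methylidenespiro[5.5]undecan-9-ol
Conditions: Cp2Ti(μ-CH2)(μ-Cl)AlMe2 (3 equiv), pyridine, THF–toluene, −40 to 0 °C
Reagents that add atoms: Tebbe reagent Cp2Ti(μ-CH2)(μ-Cl)AlMe2 C[Al-]1(C)C[Ti]([Cl+]1)(C2C=CC=C2)C3C=CC=C3
Why: Tebbe methylenation (titanium methylidene carbonyl olefination) is non-basic and works on hindered, enolisable ketones, so the neopentyl C7 carbonyl becomes the exocyclic alkene without closing the trans-bromohydrin to an epoxide or causing retro-aldol cleavage; the excess reagent covers the free hydroxyl.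

Step 7
Reactants: 11 (6R,9R,10R)-10-bromo-2,2-(ethylenedioxy)-11,11-dimethyl-7-methylidenespiro[5.5]undecan-9-ol
Product: 12 (6R,10R)-10-bromo-2,2-(ethylenedioxy)-11,11-dimethyl-7-methylidenespiro[5.5]undecan-9-one
Conditions: Dess–Martin periodinane (1.3 equiv), CH2Cl2, 0 °C to rt, 1 h
Reagents that add atoms: none
Why: Dess–Martin oxidation (hypervalent-iodine alcohol oxidation) under non-basic, non-enolising conditions gives the α-bromoketone without touching the acetal, the alkene or the C10 configuration.

Step 8
Reactants: 12 (6R,10R)-10-bromo-2,2-(ethylenedioxy)-11,11-dimethyl-7-methylidenespiro[5.5]undecan-9-one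
Product: 14 (6R,9S,10R)-10-bromo-9-hydroxy-11,11-dimethyl-7-methylidenespiro[5.5]undecan-2-one, via acetal alcohol 13 (not isolated)
Conditions: i-Bu2AlH (1.5 equiv), CH2Cl2, −78 °C; then 1 M aq HCl, THF, rt
Reagents that add atoms: water O
Why: Substrate-controlled hydride reduction: the axial C11 methyl blocks axial approach, so i-Bu2AlH attacks C9 equatorially and gives the axial 9S alcohol cis to the equatorial bromide while C2 is still masked, and the acidic work-up then hydrolyses the dioxolane (acetal hydrolysis) without harming the cis-bromohydrin or the alkene.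

Step 9
Reactants: 14 (6R,9S,10R)-10-bromo-9-hydroxy-11,11-dimethyl-7-methylidenespiro[5.5]undecan-2-one
Product: 15 (6R,9S,10R)-10-bromo-9-hydroxy-11,11-dimethyl-3,7-dimethylidenespiro[5.5]undecan-2-one
Conditions: (CH2O)n (3 equiv), i-Pr2NH·CF3CO2H (1 equiv), THF, 60 °C
Reagents that add atoms: formaldehyde C=O
Why: Ammonium-salt-mediated Mannich condensation and elimination (direct α-methylenation of a ketone) takes place at C3 because the other α-carbon, C1, is neopentyl to the spirocentre, and the mildly acidic medium leaves the bromohydrin alone.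

Step 10
Reactants: 15 (6R,9S,10R)-10-bromo-9-hydroxy-11,11-dimethyl-3,7-dimethylidenespiro[5.5]undecan-2-one
Product: 17 (3S,6R,9S,10R)-10-bromo-3-(chloromethyl)-3,9-dihydroxy-11,11-dimethyl-7-methylidenespiro[5.5]undecan-2-one, via epoxy ketone 16 (not isolated)
Conditions: H2O2 (30% aq, 1.2 equiv), NaOH (0.2 equiv), MeOH–THF, 0 °C; then conc. aq HCl, 0 °C
Reagents that add atoms: hydrogen peroxide OO; hydrogen chloride Cl
Why: Weitz–Scheffer epoxidation adds hydroperoxide to the exocyclic enone and the enolate closes the oxirane by forming the axial C3–O bond on the ring B face opposite the axial C7 (cis to C11), which fixes 3S, and chloride then opens the oxirane by SN2 attack at the primary carbon (epoxide hydrochlorination) without touching the C3–O bond; the equatorial bromide of the cis-bromohydrin has no anti hydrogen or anti oxygen and survives the brief base treatment.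

**Compound list**
1 | 3-bromocyclohex-2-en-1-one | O=C1C=C(Br)CCC1 | starting material
2 | 7-bromo-1,4-dioxaspiro[4.5]dec-6-ene | BrC1=CC2(CCC1)OCCO2 | intermediate
3 | 2-methylcyclopent-2-en-1-one | CC1=CCCC1=O | starting material
4 | 2,2-dimethylcyclopent-3-en-1-one | CC1(C)C=CCC1=O | intermediate
5 | (1,4-dioxaspiro[4.5]dec-6-en-7-yl)lithium | [Li]C1=CC2(CCC1)OCCO2 | intermediate
6 | dichloro(1,4-dioxaspiro[4.5]dec-6-en-7-yl)cerium | Cl[Ce](Cl)C1=CC2(CCC1)OCCO2 | intermediate
7 | rac-1-(1,4-dioxaspiro[4.5]dec-6-en-7-yl)-2,2-dimethylcyclopent-3-en-1-ol (racemic) | OC1(CC=CC1(C)C)C1=CC2(CCC1)OCCO2 | intermediate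
8 | (6S)-2-(2-hydroxyethoxy)-11,11-dimethylspiro[5.5]undeca-1,9-dien-7-one | O=C1CC=CC(C)(C)[C@@]12CCCC(OCCO)=C2 | intermediate
9 | (6S)-2,2-(ethylenedioxy)-11,11-dimethylspiro[5.5]undec-9-en-7-one | O=C1CC=CC(C)(C)[C@@]12CCCC3(OCCO3)C2 | intermediate
10 | (6S,9R,10R)-10-bromo-2,2-(ethylenedioxy)-9-hydroxy-11,11-dimethylspiro[5.5]undecan-7-one | O=C1C[C@@H](O)[C@H](Br)C(C)(C)[C@@]12CCCC3(OCCO3)C2 | intermediate
11 | (6R,9R,10R)-10-bromo-2,2-(ethylenedioxy)-11,11-dimethyl-7-methylidenespiro[5.5]undecan-9-ol | C=C1C[C@@H](O)[C@H](Br)C(C)(C)[C@@]12CCCC3(OCCO3)C2 | intermediate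
12 | (6R,10R)-10-bromo-2,2-(ethylenedioxy)-11,11-dimethyl-7-methylidenespiro[5.5]undecan-9-one | C=C1CC(=O)[C@H](Br)C(C)(C)[C@@]12CCCC3(OCCO3)C2 | intermediate
13 | (6R,9S,10R)-10-bromo-2,2-(ethylenedioxy)-11,11-dimethyl-7-methylidenespiro[5.5]undecan-9-ol | C=C1C[C@H](O)[C@H](Br)C(C)(C)[C@@]12CCCC3(OCCO3)C2 | intermediate
14 | (6R,9S,10R)-10-bromo-9-hydroxy-11,11-dimethyl-7-methylidenespiro[5.5]undecan-2-one | C=C1C[C@H](O)[C@H](Br)C(C)(C)[C@@]12CCCC(=O)C2 | intermediate
15 | (6R,9S,10R)-10-bromo-9-hydroxy-11,11-dimethyl-3,7-dimethylidenespiro[5.5]undecan-2-one | C=C1C[C@H](O)[C@H](Br)C(C)(C)[C@@]12CCC(=C)C(=O)C2 | intermediate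
16 | (3R,6R,9S,10R)-10-bromo-9-hydroxy-11,11-dimethyl-7-methylidenespiro[5.5]undecan-2-one carrying a spiro-oxirane at C3 (oxirane oxygen cis to C11) | C=C1C[C@H](O)[C@H](Br)C(C)(C)[C@@]12CC[C@@]3(CO3)C(=O)C2 | intermediate
17 | (3S,6R,9S,10R)-10-bromo-3-(chloromethyl)-3,9-dihydroxy-11,11-dimethyl-7-methylidenespiro[5.5]undecan-2-one (CNP0273087.1) | C=C1C[C@H](O)[C@H](Br)C(C)(C)[C@@]12CC[C@@](O)(CCl)C(=O)C2 | target

**Step count**
Total steps: 10. Longest linear sequence: 9 (3 → 4 → 7 → 9 → 10 → 11 → 12 → 14 → 15 → 17; step 1 runs in parallel).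

**Steps most likely to fail, with fallbacks**

Risk 1, step 4 (the proposed new ring expansion). The tertiary allylic alcohol may ionise instead of the acetal, turnover may be poor, or the two enantiomers of 7 may give different facial selectivity and lower the ee. The fallback uses known chemistry, sets out from 7 and comes back at 9. The acetal is hydrolysed (PPTS, acetone–H2O, rt) to racemic 3-(1-hydroxy-2,2-dimethylcyclopent-3-en-1-yl)cyclohex-2-en-1-one F1. F1 is rearranged with an achiral acid (TsOH or BF3·OEt2, CH2Cl2; acid-promoted vinylogous α-ketol rearrangement) to rac-11,11-dimethylspiro[5.5]undec-9-ene-2,7-dione F2. F2 is resolved by preparative chiral-phase SFC to (6S)-11,11-dimethylspiro[5.5]undec-9-ene-2,7-dione F3. The unhindered C2 carbonyl of F3 is then acetalised selectively (Me3SiOCH2CH2OSiMe3, cat. Me3SiOTf, −78 °C; the neopentyl C7 carbonyl does not react) to give 9.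

Risk 2, step 5 (facial selectivity of the bromonium). The selectivity rests on a conformational argument, and the other trans-bromohydrin may form as well. The fallback replaces kinetic by thermodynamic control of C10, sets out from 9 and comes back at 12. Step 5 is run without relying on selectivity, so that 10 is accompanied by (6S,9S,10S)-10-bromo-2,2-(ethylenedioxy)-9-hydroxy-11,11-dimethylspiro[5.5]undecan-7-one F4. The mixture is methylenated and oxidised as in steps 6 and 7. F4 passes through (6R,9S,10S)-10-bromo-2,2-(ethylenedioxy)-11,11-dimethyl-7-methylidenespiro[5.5]undecan-9-ol F5 to (6R,10S)-10-bromo-2,2-(ethylenedioxy)-11,11-dimethyl-7-methylidenespiro[5.5]undecan-9-one F6, which is obtained together with 12. Catalytic HBr in AcOH–H2O at rt then removes the acetal and equilibrates C10 through the enol, so that both converge on (6R,10R)-10-bromo-11,11-dimethyl-7-methylidenespiro[5.5]undecane-2,9-dione F7. With C2 flat, the methylidene group sits over C2 and the ring A chair with equatorial bromine cis to C1 is the stable one. Selective re-acetalisation of the unhindered C2 carbonyl of F7 (Me3SiOCH2CH2OSiMe3, cat. Me3SiOTf, −78 °C; the α-bromoketone next to the gem-dimethyl carbon is much slower) returns 12 as one epimer. In the main route 12 is deliberately not equilibrated, because with the acetal in place the other C10 epimer is expected to be the more stable one.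

Risk 3, step 6 (Tebbe methylenation of a neopentyl ketone with a free β-hydroxyl and a secondary bromide). The reaction may stall or give dehydration or retro-aldol products. The fallback is a two-stage Peterson olefination, sets out from 10 and comes back at 11. Me3SiCH2Li with CeCl3 (3 equiv, THF, −78 °C) adds to the C7 carbonyl to give (6S,9R,10R)-10-bromo-2,2-(ethylenedioxy)-11,11-dimethyl-7-[(trimethylsilyl)methyl]spiro[5.5]undecane-7,9-diol F8 (either C7 epimer). HF·pyridine in MeCN at 0 °C then eliminates the β-hydroxysilane (acid-mediated anti-elimination, tolerated by the acetal and the bromohydrin) to give 11.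

Further compounds
F1 | step 4 | 3-(1-hydroxy-2,2-dimethylcyclopent-3-en-1-yl)cyclohex-2-en-1-one (racemic) | OC1(CC=CC1(C)C)C1=CC(=O)CCC1
F2 | step 4 | rac-11,11-dimethylspiro[5.5]undec-9-ene-2,7-dione | O=C1CC=CC(C)(C)C12CCCC(=O)C2
F3 | step 4 | (6S)-11,11-dimethylspiro[5.5]undec-9-ene-2,7-dione | O=C1CC=CC(C)(C)[C@@]12CCCC(=O)C2
F4 | step 5 | (6S,9S,10S)-10-bromo-2,2-(ethylenedioxy)-9-hydroxy-11,11-dimethylspiro[5.5]undecan-7-one | O=C1C[C@H](O)[C@@H](Br)C(C)(C)[C@@]12CCCC3(OCCO3)C2
F5 | step 5 | (6R,9S,10S)-10-bromo-2,2-(ethylenedioxy)-11,11-dimethyl-7-methylidenespiro[5.5]undecan-9-ol | C=C1C[C@H](O)[C@@H](Br)C(C)(C)[C@@]12CCCC3(OCCO3)C2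
F6 | step 5 | (6R,10S)-10-bromo-2,2-(ethylenedioxy)-11,11-dimethyl-7-methylidenespiro[5.5]undecan-9-one | C=C1CC(=O)[C@@H](Br)C(C)(C)[C@@]12CCCC3(OCCO3)C2
F7 | step 5 | (6R,10R)-10-bromo-11,11-dimethyl-7-methylidenespiro[5.5]undecane-2,9-dione | C=C1CC(=O)[C@H](Br)C(C)(C)[C@@]12CCCC(=O)C2
F8 | step 6 | (6S,9R,10R)-10-bromo-2,2-(ethylenedioxy)-11,11-dimethyl-7-[(trimethylsilyl)methyl]spiro[5.5]undecane-7,9-diol (C7 epimers) | C[Si](C)(C)CC1(O)C[C@@H](O)[C@H](Br)C(C)(C)[C@@]12CCCC3(OCCO3)C2
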